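The route rests on cutting unit 2 (the 8-aryloxy-7-hydroxyisoflavone half) at C3–C1′, the bond between C3 of its pyranone ring C and the para carbon of the 4-hydroxyphenyl ring B, together with O1–C2 of ring C. Both carbons are donor sites, so the bond is made anodically: electrolysis of a 2-hydroxyaryl dimethylaminoenone with phenol arylates the enaminone α-carbon and lets the chelated ring-A hydroxyl close ring C with loss of dimethylamine, all in one operation. The precursor is the complete 8-chloro-isoflavone unit 1, joined through its 4′-oxygen to a 2-hydroxy-4-(methoxymethoxy)phenyl enaminone; unit 1 comes from 2-chlororesorcinol and an arylacetic acid by deoxybenzoin annulation.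

Key step: step 8

Remark on the chemistry: the target has no stereocentre; the only stereo-element in the route is the E double bond of enaminone 12 (and of transient 14), which is consumed in step 8.

Step 1
Reactants: 1 2,6-dimethoxyphenol; 2 4'-fluoroacetophenone
Product: 3 1-[4-(2,6-dimethoxyphenoxy)phenyl]ethan-1-one
Conditions: K2CO3, DMSO, 120 °C, Ar
Reagents that add atoms: none
Why: Nucleophilic aromatic substitution (SNAr), in which the para acetyl group stabilises the Meisenheimer adduct so that the potassium phenoxide of 1, hindered but strongly nucleophilic, should displace fluoride cleanly in a dipolar aprotic solvent.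

Step 2
Reactants: 3 1-[4-(2,6-dimethoxyphenoxy)phenyl]ethan-1-one
Product: 5 2-[4-(2,6-dimethoxyphenoxy)phenyl]acetic acid, via thiomorpholide 4 (not isolated)
Conditions: S8, morpholine, 130 °C; then NaOH, EtOH/H2O, reflux; then HCl (aq)
Reagents that add atoms: sulfur, S1SSSSSSS1; morpholine, C1COCCN1; sodium hydroxide, [Na+].[OH-]; water, O
Why: Willgerodt–Kindler reaction, which moves the carbonyl oxidation level of an aryl methyl ketone to the terminal carbon as the thioamide 4 (taking up sulfur and morpholine), followed by alkaline thioamide hydrolysis that replaces sulfur and morpholine by the two carboxyl oxygens from hydroxide and water and leaves the aryl ethers untouched.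

Step 3
Reactants: 5 2-[4-(2,6-dimethoxyphenoxy)phenyl]acetic acid; 6 2-chlororesorcinol
Product: 8 8-chloro-3-[4-(2,6-dimethoxyphenoxy)phenyl]-7-hydroxy-4H-chromen-4-one, via deoxybenzoin 7 (not isolated)
Conditions: 6 (1.5 equiv), BF3·OEt2 (solvent), 90 °C; then DMF, MsCl, 70 °C; H2O
Reagents that add atoms: N,N-dimethylformamide, CN(C)C=O
Why: One-pot deoxybenzoin isoflavone synthesis, in which Friedel–Crafts C-acylation takes the resorcinol (used in excess so that it outcompetes the dimethoxyphenoxy ring of a second molecule of 5) at C4, its only position ortho to one hydroxyl and para to the other, after which Vilsmeier-type formylation of the boron-chelated active methylene by DMF/MsCl supplies C2 and the ortho hydroxyl closes the pyranone by cyclodehydration.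

Step 4
Reactants: 8 8-chloro-3-[4-(2,6-dimethoxyphenoxy)phenyl]-7-hydroxy-4H-chromen-4-one
Product: 9 8-chloro-3-[4-(2,6-dihydroxyphenoxy)phenyl]-7-hydroxy-4H-chromen-4-one
Conditions: BBr3 (5 equiv), CH2Cl2, −78 °C to rt; then MeOH, H2O
Reagents that add atoms: none
Why: Lewis-acid cleavage of aryl methyl ethers by BBr3 (bromide attack on the O-methyl of the boron–ether adduct), a reaction to which the diaryl ether, the aryl chloride and the chromone are inert.

Step 5
Reactants: 9 8-chloro-3-[4-(2,6-dihydroxyphenoxy)phenyl]-7-hydroxy-4H-chromen-4-one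
Product: 10 3-[4-(3-acetyl-2,6-dihydroxyphenoxy)phenyl]-8-chloro-7-hydroxy-4H-chromen-4-one
Conditions: AcOH, BF3·OEt2 (solvent), 90 °C; then aq. NaOAc, MeOH, 60 °C
Reagents that add atoms: acetic acid, CC(=O)O
Why: Friedel–Crafts (Nencki-type) C-acetylation of a resorcinol, directed to the equivalent C4/C6 positions of the 2-aryloxyresorcinol ring because it is by far the most electron-rich arene present, with acetic acid in place of the anhydride to avoid further acylation of the new methyl ketone and a mild hydrolytic work-up to break the boron chelate.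

Step 6
Reactants: 10 3-[4-(3-acetyl-2,6-dihydroxyphenoxy)phenyl]-8-chloro-7-hydroxy-4H-chromen-4-one
Product: 11 3-{4-[3-acetyl-2-hydroxy-6-(methoxymethoxy)phenoxy]phenyl}-8-chloro-7-(methoxymethoxy)-4H-chromen-4-one
Conditions: MOMCl (2.2 equiv), K2CO3, acetone, 0 °C to rt
Reagents that add atoms: chloromethyl methyl ether, COCCl
Why: Williamson-type O-alkylation under weak-base conditions, which should take the two free, more acidic hydroxyls (O7 of unit 1 and the one para to the acetyl group) and spare the hydroxyl ortho to the acetyl group, held in an intramolecular hydrogen bond.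

Step 7
Reactants: 11 3-{4-[3-acetyl-2-hydroxy-6-(methoxymethoxy)phenoxy]phenyl}-8-chloro-7-(methoxymethoxy)-4H-chromen-4-one
Product: 12 (E)-1-{3-[4-(8-chloro-7-(methoxymethoxy)-4-oxo-4H-chromen-3-yl)phenoxy]-2-hydroxy-4-(methoxymethoxy)phenyl}-3-(dimethylamino)prop-2-en-1-one
Conditions: Me2NCH(OMe)2, toluene, 90 °C
Reagents that add atoms: N,N-dimethylformamide dimethyl acetal, COC(OC)N(C)C
Why: Amide-acetal condensation of a methyl ketone to the E-configured dimethylaminoenone (enaminone synthesis), the standard entry to 2-hydroxyaryl enaminones, run without acid so that the MOM acetals and the open-chain enaminone persist.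

Step 8
Reactants: 12 (E)-1-{3-[4-(8-chloro-7-(methoxymethoxy)-4-oxo-4H-chromen-3-yl)phenoxy]-2-hydroxy-4-(methoxymethoxy)phenyl}-3-(dimethylamino)prop-2-en-1-one; 13 phenol
Product: 15 8-chloro-3-[4-({3-(4-hydroxyphenyl)-7-(methoxymethoxy)-4-oxo-4H-chromen-8-yl}oxy)phenyl]-7-(methoxymethoxy)-4H-chromen-4-one, via α-aryl enaminone 14 (not isolated)
Conditions: undivided cell, boron-doped diamond anode, Pt cathode, constant current 5 mA cm−2, 2.5 F mol−1; phenol (5 equiv), 2,6-lutidine (2 equiv), Bu4NPF6 (0.1 M), HFIP, 25 °C
Reagents that add atoms: none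
Why: Proposed new method: at the diamond anode in HFIP, phenol (in excess, its oxidation eased by proton transfer to the non-nucleophilic base 2,6-lutidine) should give a solvent-stabilised phenoxyl radical whose para carbon is captured by the nucleophilic α-carbon of 12 (should 12 be oxidised first, its radical cation is expected to be intercepted at the same α-carbon by the phenol π-system, so both polarities lead to the C3–C1′ bond); removal of a second electron and a proton rearomatises the phenol ring to 14 or its iminium ion, and the cathode discharges the released protons as hydrogen. The chelated ortho hydroxyl then adds to the aminomethylene carbon (future C2) in a six-membered closure, 6-exo-trig on the iminium ion or 6-endo-trig oxa-Michael on neutral 14, and β-elimination of dimethylamine aromatises ring C to the 4-pyranone. Nearest precedent in type: diamond-anode electrolyses that cross-couple phenols with arenes in HFIP, and electro-oxidative α-thiolation, α-selenylation or α-halogenation of o-hydroxyaryl enaminones that end in chromone ring closure. No stereocentre is created. Two selectivities are needed, coupling at the para instead of an ortho position of phenol and hetero- instead of homo-coupling, and the steric demand of the aroyl-bearing α-carbon, the excess of cheap phenol and the hydrogen-bonding solvent should secure them; the phenol of 12 is tied up in its hydrogen bond to the carbonyl and its aryl ether rings carry acceptor groups, while product 15, a phenol attached to a chromone, should be harder to oxidise than phenol itself. The lutidine buffer keeps anodically generated acid away from the MOM acetals.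

Step 9
Reactants: 15 8-chloro-3-[4-({3-(4-hydroxyphenyl)-7-(methoxymethoxy)-4-oxo-4H-chromen-8-yl}oxy)phenyl]-7-(methoxymethoxy)-4H-chromen-4-one
Product: 16 bisoflavolin J, 8-chloro-7-hydroxy-3-[4-({7-hydroxy-3-(4-hydroxyphenyl)-4-oxo-4H-chromen-8-yl}oxy)phenyl]-4H-chromen-4-one
Conditions: HCl (3 M in MeOH), THF, 45 °C
Reagents that add atoms: none
Why: Acid-catalysed acetal cleavage (MOM removal) with transfer of the methoxymethyl groups to methanol, under which the chromones, the diaryl ether and the aryl chloride are stable.

Compound list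
1 | 2,6-dimethoxyphenol | COc1cccc(OC)c1O | starting material
2 | 4'-fluoroacetophenone | CC(=O)c1ccc(F)cc1 | starting material
3 | 1-[4-(2,6-dimethoxyphenoxy)phenyl]ethan-1-one | CC(=O)c1ccc(Oc2c(OC)cccc2OC)cc1 | intermediate
4 | 2-[4-(2,6-dimethoxyphenoxy)phenyl]-1-(morpholin-4-yl)ethane-1-thione (thiomorpholide) | S=C(Cc1ccc(Oc2c(OC)cccc2OC)cc1)N1CCOCC1 | intermediate
5 | 2-[4-(2,6-dimethoxyphenoxy)phenyl]acetic acid | OC(=O)Cc1ccc(Oc2c(OC)cccc2OC)cc1 | intermediate
6 | 2-chlororesorcinol (2-chlorobenzene-1,3-diol) | Oc1cccc(O)c1Cl | starting material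
7 | 1-(3-chloro-2,4-dihydroxyphenyl)-2-[4-(2,6-dimethoxyphenoxy)phenyl]ethan-1-one (deoxybenzoin) | O=C(Cc1ccc(Oc2c(OC)cccc2OC)cc1)c1ccc(O)c(Cl)c1O | intermediate
8 | 8-chloro-3-[4-(2,6-dimethoxyphenoxy)phenyl]-7-hydroxy-4H-chromen-4-one | COc1cccc(OC)c1Oc1ccc(-c2coc3c(Cl)c(O)ccc3c2=O)cc1 | intermediate
9 | 8-chloro-3-[4-(2,6-dihydroxyphenoxy)phenyl]-7-hydroxy-4H-chromen-4-one | Oc1cccc(O)c1Oc1ccc(-c2coc3c(Cl)c(O)ccc3c2=O)cc1 | intermediate
10 | 3-[4-(3-acetyl-2,6-dihydroxyphenoxy)phenyl]-8-chloro-7-hydroxy-4H-chromen-4-one | CC(=O)c1ccc(O)c(Oc2ccc(-c3coc4c(Cl)c(O)ccc4c3=O)cc2)c1O | intermediate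
11 | 3-{4-[3-acetyl-2-hydroxy-6-(methoxymethoxy)phenoxy]phenyl}-8-chloro-7-(methoxymethoxy)-4H-chromen-4-one | CC(=O)c1ccc(OCOC)c(Oc2ccc(-c3coc4c(Cl)c(OCOC)ccc4c3=O)cc2)c1O | intermediate
12 | (E)-1-{3-[4-(8-chloro-7-(methoxymethoxy)-4-oxo-4H-chromen-3-yl)phenoxy]-2-hydroxy-4-(methoxymethoxy)phenyl}-3-(dimethylamino)prop-2-en-1-one | CN(C)/C=C/C(=O)c1ccc(OCOC)c(Oc2ccc(-c3coc4c(Cl)c(OCOC)ccc4c3=O)cc2)c1O | intermediate
13 | phenol | Oc1ccccc1 | starting material
14 | (E)-1-{3-[4-(8-chloro-7-(methoxymethoxy)-4-oxo-4H-chromen-3-yl)phenoxy]-2-hydroxy-4-(methoxymethoxy)phenyl}-3-(dimethylamino)-2-(4-hydroxyphenyl)prop-2-en-1-one (α-aryl enaminone) | CN(C)/C=C(\c1ccc(O)cc1)C(=O)c1ccc(OCOC)c(Oc2ccc(-c3coc4c(Cl)c(OCOC)ccc4c3=O)cc2)c1O | intermediate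
15 | 8-chloro-3-[4-({3-(4-hydroxyphenyl)-7-(methoxymethoxy)-4-oxo-4H-chromen-8-yl}oxy)phenyl]-7-(methoxymethoxy)-4H-chromen-4-one | COCOc1ccc2c(=O)c(-c3ccc(O)cc3)coc2c1Oc1ccc(-c2coc3c(Cl)c(OCOC)ccc3c2=O)cc1 | intermediate
16 | bisoflavolin J, 8-chloro-7-hydroxy-3-[4-({7-hydroxy-3-(4-hydroxyphenyl)-4-oxo-4H-chromen-8-yl}oxy)phenyl]-4H-chromen-4-one | O=c1c(-c2ccc(Oc3c(O)ccc4c(=O)c(-c5ccc(O)cc5)coc34)cc2)coc2c(Cl)c(O)ccc12 | target

Total step count: 9 steps.
Longest linear sequence: 9 steps (1 → 3 → 5 → 8 → 9 → 10 → 11 → 12 → 15 → 16).

Steps most likely to fail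

1. Step 8 (bears the label "Proposed new method:").
- What may go wrong: the anode may oxidise the enaminone or the aryl ether rings unproductively instead of engaging phenol. Phenol may homo-couple or polymerise on the electrode and passivate it. Ortho coupling may compete with para coupling. Anodic acid may strip the MOM acetals and expose oxidisable phenols.
- Fallback (known chemistry): setting out from 12, iodine with pyridine in CHCl3 at room temperature should effect iodocyclisation with loss of dimethylamine to 8-chloro-3-[4-({3-iodo-7-(methoxymethoxy)-4-oxo-4H-chromen-8-yl}oxy)phenyl]-7-(methoxymethoxy)-4H-chromen-4-one F1. Suzuki–Miyaura coupling of F1 with 4-hydroxyphenylboronic acid (Pd(PPh3)4, zerovalent palladium, Na2CO3, DME/H2O, 80 °C), in which the C–I bond reacts far faster than the aryl chloride, comes back to the route at 15.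

2. Step 5.
- What may go wrong: C-acetylation of the boron-complexed, chromone-bearing triol may stall. It may also be diverted to O-acetates or to boron chelates that acylate further at the new methyl ketone.
- Fallback: setting out from 8 (before demethylation), Friedel–Crafts acetylation with AcCl/AlCl3 in CH2Cl2 (0 °C to reflux) should acylate the dimethoxy ring ortho to one methoxy group and para to the other. The aluminium chelate of the new ketone should then cleave the adjacent methoxy group. After a brief K2CO3/MeOH treatment to remove any acetate on O7, this gives 3-[4-(3-acetyl-2-hydroxy-6-methoxyphenoxy)phenyl]-8-chloro-7-hydroxy-4H-chromen-4-one F2. BBr3 in CH2Cl2 then removes the remaining methyl group and comes back to the route at 10, replacing steps 4 and 5.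

3. Step 2.
- What may go wrong: the Willgerodt–Kindler rearrangement may stop at partial conversion or give polysulfide tars, and hydrolysis of the thioamide may be slow, so that material is lost early.
- Fallback: setting out from 1, copper-catalysed Ullmann diaryl ether coupling with methyl 2-(4-bromophenyl)acetate (CuI, picolinic acid, K3PO4, DMSO, 90 °C) should give methyl 2-[4-(2,6-dimethoxyphenoxy)phenyl]acetate F3. Saponification (LiOH, THF/H2O; then HCl) comes back to the route at 5, bypassing 3 and 4.

Further compounds
F1 | step 8 | 8-chloro-3-[4-({3-iodo-7-(methoxymethoxy)-4-oxo-4H-chromen-8-yl}oxy)phenyl]-7-(methoxymethoxy)-4H-chromen-4-one | COCOc1ccc2c(=O)c(I)coc2c1Oc1ccc(-c2coc3c(Cl)c(OCOC)ccc3c2=O)cc1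
F2 | step 5 | 3-[4-(3-acetyl-2-hydroxy-6-methoxyphenoxy)phenyl]-8-chloro-7-hydroxy-4H-chromen-4-one | CC(=O)c1ccc(OC)c(Oc2ccc(-c3coc4c(Cl)c(O)ccc4c3=O)cc2)c1O
F3 | step 2 | methyl 2-[4-(2,6-dimethoxyphenoxy)phenyl]acetate | COC(=O)Cc1ccc(Oc2c(OC)cccc2OC)cc1
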